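All runs stem from a simulated flask for substances that don't exist, and the scatter is random.

Product in these flasks is counted in percent of the substrate charged, and I had earlier runs to set it against.

the same everywhere: reagent 0.351 M

| charge | substrate | free catalyst | remark | time |
|---|---|---|---|---|
| Tuesday's | 0.41 M | 3.7 mM | run made earlier |  |
| Friday's | 2.3 M | 3.7 mM | run made earlier |  |
| Monday's | 0.37 M | 5.2 mM | run made earlier |  |
| elm | 0.37 M | 3.7 mM |  | 20 h |
| maple | 1.5 M | 8.0 mM |  | 20 h |

| run | time / h | product / % | substrate / % |
|---|---|---|---|
| Tuesday's | 1.50 | 19.5 | 80.6 |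
| Tuesday's | 4.00 | 40.4 | 57.0 |
| Tuesday's | 8.00 | 60.0 | 40.8 |
| Tuesday's | 20.0 | 77.1 | 21.6 |
| Friday's | 5.00 | 8.2 | 90.7 |
| Friday's | 10.0 | 10.9 | 88.4 |
| Friday's | 15.0 | 13.5 | 85.6 |
| Friday's | 20.0 | 14.3 | 85.1 |
| Monday's | 2.50 | 39.6 | 57.6 |
| Monday's | 8.00 | 74.8 | 24.5 |
| Monday's | 12.0 | 84.0 | 15.7 |
| Monday's | 20.0 | 92.2 | 7.5 |

(scatter of a reading: 1 percentage point)

- which of the two ends with the higher amount of product, in percent of the substrate charged ("neither" if they lie within 2 percentage points) (elm / maple / neither)
- product at the end, in percent of the substrate charged, elm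
- product at the end, in percent of the substrate charged, maple



Friday's run slowed, reading 13.5% at 15.0 h and 14.3% at 20.0 h. In molar terms that last reading was 0.329 M, close to the 0.351 M of reagent charged, so I read reagent as consumed about one to one. That left two amounts to hold against each other, [reagent] charged and [substrate] charged. Their ratio is the reagent ceiling, the product in percent of the substrate charged once the limiting reagent is consumed: for maple, 23.4%.

Friday's last reading of product stood at 93.7% of its reagent charge with 3.7 mM of catalyst, and maple carried twice that catalyst, so I put maple at its ceiling. Elm's ceiling was 94.9%. But Monday's run, elm's charges with 5.2 mM of catalyst, read 92.2% at 20.0 h, so I expected elm, with 3.7 mM, to end below that ceiling. Tuesday's run, with nearly elm's charges, still read 77.1% at 20.0 h, higher than maple's ceiling, so I put elm ahead.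

The forecast gave elm 86.5% and maple 23%, with elm ahead, holding that in maple “reagent is essentially used up”.

Elm ended at 87.0% and maple at 23.0%.

    reagent + free catalyst → catalyst intermediate A (k = 68.0 /M/h)
    catalyst intermediate A ⇌ catalyst intermediate B (K = 0.860, k = 1100 /h)
    substrate + catalyst intermediate B → catalyst intermediate C (k = 12000 /M/h)
    catalyst intermediate C → catalyst intermediate D (k = 110 /h)
    catalyst intermediate D ⇌ free catalyst + product (K = 0.310 M, k = 4000 /h)
    catalyst intermediate C → spent catalyst (k = 0.130 /h)

In maple, the half-life of reagent by its conversion with free catalyst into catalyst intermediate A stood at 2.2 h at 1.91 h, far shorter than the 20 h of the run. Maple ended with 0.49% of its charged reagent and 77% of its charged substrate still there, unbound, and with product at 23.0% against a ceiling of 23.4%. The neighbouring flask, maple with 0.60 M of substrate, had a ceiling of 58.5%, and it ended at 57.5%.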